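**Plan**
1. Retrosynthesis cuts C16–C1′ (SN2′ allylation that also creates the exocyclic methylene and the C1′ centre), C14–C15 (alkenyl anion plus oxirane), the C8–O/C8–CH3 pair back to a C8 ketone, C7 out of ring B (one-carbon ring enlargement), C9–C11 (Michael addition) and C10–C9 (allylation).
2. Forward: ring A comes from 2,2,6-trimethylcyclohexanone; allylation sets C10; Wacker oxidation and aldol condensation close the five-membered ring C5–C6–C8–C9–C10; the key step inserts C7 to give ring B; the chain C11–C16 is grown; ring C is attached last as an achiral allylic chloride.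
3. Enabling feature: in the cyclopentenone the C8 carbonyl is flanked by the sp2 carbon C6 and the sp3 carbon C9, so a carbenoid placed on C8 is homologated by shift of C6; the C8 ketone and the C5=C6 alkene that result are the handles for C5, C9 and C8.
4. Stereochemistry: C10 from the chiral Pd catalyst; C5 by hydrogenation anti to the angular methyl; C9 by equilibration next to the C8 ketone; C8 by α-face epoxidation and hydride opening; the E alkene by syn-hydrozirconation and retentive substitution; C1′ from the chiral Cu catalyst.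
5. Locants: labdane-type numbering for the decalin (ring A = C1–C5, C10; ring B = C5–C10; chain C11–C16 from C9), C1′–C6′ for ring C.

Key step: step 7

Assumption: (R)-t-Bu-PHOX is taken to give the (R)-allyl ketone 4, the mirror image of the sense known for the (S)-ligand.
Assumption: in 8-ketone 17 the equatorial (9β) side chain is the thermodynamic epimer.
Assumption: the (S,S,S)-phosphoramidite of step 20 is taken to give the (S) centre at C1′; if a trial with a simple Grignard reagent shows the opposite sense, its enantiomer is used.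

Step 1
Reactants: 1 2,2,6-trimethylcyclohexan-1-one
Product: 3 allyl 2,6,6-trimethylcyclohex-1-en-1-yl carbonate, via lithium enolate 2 (not isolated)
Conditions: LiN(SiMe3)2, THF, −78 °C; allyl chloroformate, −78 to 0 °C
Reagents that add atoms: allyl chloroformate C=CCOC(=O)Cl
Why: The only enolisable position gives one tetrasubstituted enolate, which the hard chloroformate acylates on oxygen (enol carbonate formation); no stereocentre remains.

Step 2
Reactants: 3 allyl 2,6,6-trimethylcyclohex-1-en-1-yl carbonate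
Product: 4 (2R)-2,6,6-trimethyl-2-(prop-2-en-1-yl)cyclohexan-1-one
Conditions: Pd2(dba)3 (2.5 mol %), (R)-t-Bu-PHOX (6 mol %), THF, 25 °C
Reagents that add atoms: none
Why: Decarboxylative asymmetric Tsuji allylation: zerovalent palladium ionises the allyl carbonate, CO2 is lost and the chiral palladium enolate–allyl pair recombines, setting the quaternary C10 centre under ligand control.

Step 3
Reactants: 4 (2R)-2,6,6-trimethyl-2-(prop-2-en-1-yl)cyclohexan-1-one
Product: 5 (2R)-2,6,6-trimethyl-2-(2-oxopropyl)cyclohexan-1-one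
Conditions: PdCl2 (10 mol %), Cu(OAc)2 (25 mol %), O2 (1 atm), DMA/H2O, 25 °C
Reagents that add atoms: water O
Why: Wacker oxidation of the terminal alkene gives the methyl ketone with Markovnikov selectivity and leaves the quaternary centre untouched.

Step 4
Reactants: 5 (2R)-2,6,6-trimethyl-2-(2-oxopropyl)cyclohexan-1-one
Product: 7 (7aR)-4,4,7a-trimethyl-1,4,5,6,7,7a-hexahydro-2H-inden-2-one, via aldol 6 (not isolated)
Conditions: KOH (cat.), xylenes, 110 °C, Dean–Stark
Reagents that add atoms: none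
Why: Intramolecular aldol condensation: the methyl ketone enolate adds to the ring ketone (5-exo closure of ring C5–C6–C8–C9–C10) and the ketol loses water to give the enone.

Step 5
Reactants: 7 (7aR)-4,4,7a-trimethyl-1,4,5,6,7,7a-hexahydro-2H-inden-2-one; 8 but-3-en-2-one
Product: 10 (7aR)-4,4,7a-trimethyl-1-(3-oxobutyl)-1,4,5,6,7,7a-hexahydro-2H-inden-2-one (C1 epimers), via lithium dienolate 9 (not isolated)
Conditions: LiN(i-Pr)2, THF, −78 °C; 8, −78 °C; aq NH4Cl
Reagents that add atoms: none
Why: Deprotonation can only occur at C9 because both γ carbons are quaternary, and Michael addition of this cross-conjugated enolate installs C11–C14; the C9 configuration is left open because step 8 corrects it.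

Step 6
Reactants: 10 (7aR)-4,4,7a-trimethyl-1-(3-oxobutyl)-1,4,5,6,7,7a-hexahydro-2H-inden-2-one
Product: 11 (7aR)-4,4,7a-trimethyl-1-[2-(2-methyl-1,3-dioxolan-2-yl)ethyl]-1,4,5,6,7,7a-hexahydro-2H-inden-2-one
Conditions: ethane-1,2-diol, PPTS (cat.), benzene, reflux, Dean–Stark
Reagents that add atoms: ethane-1,2-diol OCCO
Why: Acetalisation is chemoselective for the unhindered saturated methyl ketone over the conjugated, hindered ring carbonyl and protects C13 during steps 7 and 9.

Step 7
Reactants: 11 (7aR)-4,4,7a-trimethyl-1-[2-(2-methyl-1,3-dioxolan-2-yl)ethyl]-1,4,5,6,7,7a-hexahydro-2H-inden-2-one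
Product: 15 (8aR)-5,5,8a-trimethyl-1-[2-(2-methyl-1,3-dioxolan-2-yl)ethyl]-3,5,6,7,8,8a-hexahydronaphthalen-2(1H)-one (C1 epimers), via dibromomethyl alkoxide 12 (not isolated), via oxido carbenoid 13 (not isolated), via lithium dienolate 14 (not isolated)
Conditions: CH2Br2, lithium 2,2,6,6-tetramethylpiperidide, THF, −78 °C; n-BuLi (2 equiv), −78 to 0 °C; AcOH, −78 °C
Reagents that add atoms: dibromomethane BrCBr
Why: LiCHBr2, formed in the flask, adds 1,2 to the C8 carbonyl to give alkoxide 12, bromine–lithium exchange gives the β-oxido carbenoid 13, and on warming the alkenyl carbon C6 shifts from C8 to the carbenoid carbon (the new C7) with loss of LiBr to give dienolate 14, which is protonated at C7. The closest known reaction type is the ring enlargement of cyclic ketones through β-oxido carbenoids, a one-pot relative of the Tiffeneau–Demjanov homologation. No ring is closed by cyclisation: the five-membered ring C5–C6–C8–C9–C10 becomes ring B by a 1,2-shift that inserts C7 between C8 and C6. No stereocentre is created and C10 is untouched; the step delivers the C8 ketone and the C5=C6 alkene through which C5, C9 and C8 are set in steps 8, 12 and 13. The step needs migration of C6 and not of C9, which the higher migratory aptitude of an sp2 carbon over a hindered sp3 carbon should secure, and 1,2- and not 1,4-addition, which the hard carbenoid nucleophile and the fully substituted β-carbon C5 secure.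

Step 8
Reactants: 15 (8aR)-5,5,8a-trimethyl-1-[2-(2-methyl-1,3-dioxolan-2-yl)ethyl]-3,5,6,7,8,8a-hexahydronaphthalen-2(1H)-one
Product: 17 (1R,4aS,8aS)-5,5,8a-trimethyl-1-[2-(2-methyl-1,3-dioxolan-2-yl)ethyl]octahydronaphthalen-2(1H)-one, via decalone epimer mixture 16 (not isolated)
Conditions: H2 (3 atm), Pd/C, EtOAc, 25 °C; then NaOMe (cat.), MeOH, 25 °C
Reagents that add atoms: none
Why: Heterogeneous hydrogenation should deliver hydrogen to C5 from the α face, opposite the axial C10 and C4 methyl groups, to give the trans ring fusion, and methoxide then equilibrates the enolisable C9 centre to the equatorial 9β side chain.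

Step 9
Reactants: 17 (1R,4aS,8aS)-5,5,8a-trimethyl-1-[2-(2-methyl-1,3-dioxolan-2-yl)ethyl]octahydronaphthalen-2(1H)-one
Product: 18 2-methyl-2-{2-[(1S,4aS,8aS)-5,5,8a-trimethyl-2-methylidenedecahydronaphthalen-1-yl]ethyl}-1,3-dioxolane
Conditions: Ph3PCH3Br, KOt-Bu, toluene, 90 °C
Reagents that add atoms: methyltriphenylphosphonium bromide C[P+](c1ccccc1)(c1ccccc1)c1ccccc1.[Br-]
Why: Wittig methylenation of the hindered C8 ketone; C9 stays at its equilibrium configuration and cannot epimerise afterwards.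

Step 10
Reactants: 18 2-methyl-2-{2-[(1S,4aS,8aS)-5,5,8a-trimethyl-2-methylidenedecahydronaphthalen-1-yl]ethyl}-1,3-dioxolane
Product: 19 4-[(1S,4aS,8aS)-5,5,8a-trimethyl-2-methylidenedecahydronaphthalen-1-yl]butan-2-one
Conditions: PPTS (cat.), acetone/H2O, 55 °C
Reagents that add atoms: water O
Why: Mild acetal hydrolysis unmasks the methyl ketone without isomerising the exocyclic alkene.

Step 11
Reactants: 19 4-[(1S,4aS,8aS)-5,5,8a-trimethyl-2-methylidenedecahydronaphthalen-1-yl]butan-2-one
Product: 23 (1S,4aS,8aS)-5,5,8a-trimethyl-2-methylidene-1-(pent-3-yn-1-yl)decahydronaphthalene, via lithium enolate 20 (not isolated), via enol phosphate 21 (not isolated), via lithium acetylide 22 (not isolated)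
Conditions: LiN(i-Pr)2, THF, −78 °C; ClP(O)(OEt)2, −78 to 25 °C; LiN(i-Pr)2 (2.2 equiv), −78 to 25 °C; MeI, 25 °C
Reagents that add atoms: iodomethane CI
Why: Kinetic enolisation at the methyl group, O-phosphorylation, elimination of the enol phosphate to the terminal acetylide and C-methylation turn the C13 carbonyl into the C13≡C14 alkyne that carries the future C14 methyl group.

Step 12
Reactants: 23 (1S,4aS,8aS)-5,5,8a-trimethyl-2-methylidene-1-(pent-3-yn-1-yl)decahydronaphthalene
Product: 24 (1R,2R,4aS,8aS)-5,5,8a-trimethyl-1-(pent-3-yn-1-yl)octahydro-1H-spiro[naphthalene-2,2'-oxirane]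
Conditions: mCPBA, NaHCO3, CH2Cl2, 0 °C
Reagents that add atoms: 3-chloroperoxybenzoic acid O=C(OO)c1cccc(Cl)c1
Why: Prilezhaev epoxidation of the only alkene from the α face, anti to the axial C10 methyl group, fixes the C8–O bond; the alkyne is inert.

Step 13
Reactants: 24 (1R,2R,4aS,8aS)-5,5,8a-trimethyl-1-(pent-3-yn-1-yl)octahydro-1H-spiro[naphthalene-2,2'-oxirane]
Product: 25 (1R,2R,4aS,8aS)-2,5,5,8a-tetramethyl-1-(pent-3-yn-1-yl)decahydronaphthalen-2-ol
Conditions: LiAlH4, THF, 0 to 40 °C; aq NaOH work-up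
Reagents that add atoms: none
Why: Hydride opens the spiro-epoxide at its CH2 carbon (SN2), giving the C8 methyl group and the equatorial 8α tertiary alcohol with retention at C8.

Step 14
Reactants: 25 (1R,2R,4aS,8aS)-2,5,5,8a-tetramethyl-1-(pent-3-yn-1-yl)decahydronaphthalen-2-ol
Product: 27 (1R,2R,4aS,8aS)-1-[(3E)-4-iodopent-3-en-1-yl]-2,5,5,8a-tetramethyldecahydronaphthalen-2-ol, via alkenylzirconocene 26 (not isolated)
Conditions: Cp2Zr(H)Cl (2.5 equiv), THF, 40 °C; I2, 0 °C
Reagents that add atoms: iodine II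
Why: Syn-hydrozirconation, equilibrated by excess reagent, should place zirconium on the alkyne carbon next to the small methyl group, and iodinolysis with retention gives the (E)-2-iodoalkene that fixes the alkene geometry.

Step 15
Reactants: 27 (1R,2R,4aS,8aS)-1-[(3E)-4-iodopent-3-en-1-yl]-2,5,5,8a-tetramethyldecahydronaphthalen-2-ol
Product: 29 (1R,2R,4aS,8aS)-1-[(3E)-6-hydroxy-4-methylhex-3-en-1-yl]-2,5,5,8a-tetramethyldecahydronaphthalen-2-ol, via alkenyllithium 28 (not isolated)
Conditions: t-BuLi (3.1 equiv), Et2O, −78 °C; oxirane, −78 to 0 °C; aq NH4Cl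
Reagents that add atoms: oxirane C1CO1
Why: Iodine–lithium exchange proceeds with retention of alkene geometry and the alkenyllithium opens oxirane, adding C15 and C16.

Step 16
Reactants: 29 (1R,2R,4aS,8aS)-1-[(3E)-6-hydroxy-4-methylhex-3-en-1-yl]-2,5,5,8a-tetramethyldecahydronaphthalen-2-ol
Product: 31 (1R,2R,4aS,8aS)-1-[(3E)-6-bromo-4-methylhex-3-en-1-yl]-2,5,5,8a-tetramethyldecahydronaphthalen-2-ol, via mesylate 30 (not isolated)
Conditions: MsCl, Et3N, CH2Cl2, −20 °C; LiBr, acetone, 40 °C
Reagents that add atoms: lithium bromide [Li+].[Br-]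
Why: The primary alcohol is sulfonylated selectively over the hindered tertiary one and displaced by bromide (SN2).

Step 17
Reactants: 32 3-methylcyclohex-2-en-1-one
Product: 34 3,3-dimethylcyclohex-1-en-1-yl trifluoromethanesulfonate, via lithium enolate 33 (not isolated)
Conditions: Me2CuLi (from MeLi and CuI), Et2O, 0 °C; PhNTf2, THF, 0 to 25 °C
Reagents that add atoms: lithium dimethylcuprate [Li+].C[Cu-]C; N-phenylbis(trifluoromethanesulfonimide) O=S(=O)(N(c1ccccc1)S(=O)(=O)C(F)(F)F)C(F)(F)F
Why: Conjugate addition creates the gem-dimethyl carbon and a regiodefined enolate, which is trapped as the enol triflate with its double bond toward the CMe2 carbon.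

Step 18
Reactants: 34 3,3-dimethylcyclohex-1-en-1-yl trifluoromethanesulfonate
Product: 35 (3,3-dimethylcyclohex-1-en-1-yl)methanol
Conditions: Bu3SnCH2OH, Pd(PPh3)4 (5 mol %), LiCl, 1,4-dioxane, 100 °C
Reagents that add atoms: (tributylstannyl)methanol CCCC[Sn](CCCC)(CCCC)CO
Why: Stille coupling transfers the hydroxymethyl group to the alkenyl triflate.

Step 19
Reactants: 35 (3,3-dimethylcyclohex-1-en-1-yl)methanol
Product: 37 1-(chloromethyl)-3,3-dimethylcyclohex-1-ene, via mesylate 36 (not isolated)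
Conditions: MsCl, LiCl, 2,4,6-collidine, DMF, 0 °C
Reagents that add atoms: lithium chloride [Li+].[Cl-]
Why: Mesylation and chloride displacement at the primary allylic carbon give the allylic chloride without allylic transposition.

Step 20
Reactants: 31 (1R,2R,4aS,8aS)-1-[(3E)-6-bromo-4-methylhex-3-en-1-yl]-2,5,5,8a-tetramethyldecahydronaphthalen-2-ol; 37 1-(chloromethyl)-3,3-dimethylcyclohex-1-ene
Product: 40 ambrein, via chloromagnesium alkoxide 38 (not isolated), via Grignard reagent 39 (not isolated)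
Conditions: i-PrMgCl (1.0 equiv), THF, 0 °C; Mg, THF, 40 °C; then 37 (1.5 equiv), copper thiophene-2-carboxylate (3 mol %), O,O′-(S)-1,1′-binaphthyl-2,2′-diyl N,N-bis[(S)-1-(2-methoxyphenyl)ethyl]phosphoramidite (3.3 mol %), CH2Cl2, −78 °C; aq NH4Cl
Reagents that add atoms: none
Why: Copper-catalysed asymmetric allylic alkylation (SN2′): the alkylcopper should attack the ring CH carbon next to the CMe2 group anti to chloride, which moves the double bond to the exocyclic position and creates the C1′ stereocentre under control of the chiral ligand, far from the decalin stereocentres.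

**Compound list**
1 | 2,2,6-trimethylcyclohexan-1-one (racemic) | CC1CCCC(C)(C)C1=O | starting material
2 | lithium 2,6,6-trimethylcyclohex-1-en-1-olate | [Li]OC1=C(C)CCCC1(C)C | intermediate
3 | allyl 2,6,6-trimethylcyclohex-1-en-1-yl carbonate | C=CCOC(=O)OC1=C(C)CCCC1(C)C | intermediate
4 | (2R)-2,6,6-trimethyl-2-(prop-2-en-1-yl)cyclohexan-1-one | C=CC[C@@]1(C)CCCC(C)(C)C1=O | intermediate
5 | (2R)-2,6,6-trimethyl-2-(2-oxopropyl)cyclohexan-1-one | CC(=O)C[C@@]1(C)CCCC(C)(C)C1=O | intermediate
6 | (7aR)-3a-hydroxy-4,4,7a-trimethyloctahydro-2H-inden-2-one (aldol, C3a epimers) | O=C1C[C@@]2(C)CCCC(C)(C)C2(O)C1 | intermediate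
7 | (7aR)-4,4,7a-trimethyl-1,4,5,6,7,7a-hexahydro-2H-inden-2-one | O=C1C[C@@]2(C)CCCC(C)(C)C2=C1 | intermediate
8 | but-3-en-2-one | C=CC(C)=O | starting material
9 | lithium dienolate of 7 (deprotonated at C1) | [Li]OC1=C[C@@]2(C)CCCC(C)(C)C2=C1 | intermediate
10 | (7aR)-4,4,7a-trimethyl-1-(3-oxobutyl)-1,4,5,6,7,7a-hexahydro-2H-inden-2-one (C1 epimers) | O=C1C(CCC(C)=O)[C@@]2(C)CCCC(C)(C)C2=C1 | intermediate
11 | (7aR)-4,4,7a-trimethyl-1-[2-(2-methyl-1,3-dioxolan-2-yl)ethyl]-1,4,5,6,7,7a-hexahydro-2H-inden-2-one (C1 epimers) | O=C1C(CCC3(C)OCCO3)[C@@]2(C)CCCC(C)(C)C2=C1 | intermediate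
12 | lithium alkoxide of the 2-(dibromomethyl) carbinol from 11 | [Li]OC1(C(Br)Br)C(CCC3(C)OCCO3)[C@@]2(C)CCCC(C)(C)C2=C1 | intermediate
13 | β-oxido carbenoid (2-[bromo(lithio)methyl] lithium alkoxide) | [Li]OC1(C([Li])Br)C(CCC3(C)OCCO3)[C@@]2(C)CCCC(C)(C)C2=C1 | intermediate
14 | lithium dienolate of 15 | CC1(OCCO1)CCC2[C@@]3(C)CCCC(C)(C)C3=CC=C2O[Li] | intermediate
15 | (8aR)-5,5,8a-trimethyl-1-[2-(2-methyl-1,3-dioxolan-2-yl)ethyl]-3,5,6,7,8,8a-hexahydronaphthalen-2(1H)-one (C1 epimers) | CC1(OCCO1)CCC2[C@@]3(C)CCCC(C)(C)C3=CCC2=O | intermediate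
16 | (4aS,8aS)-5,5,8a-trimethyl-1-[2-(2-methyl-1,3-dioxolan-2-yl)ethyl]octahydronaphthalen-2(1H)-one (C1 epimers) | CC1(OCCO1)CCC2[C@@]3(C)CCCC(C)(C)[C@@H]3CCC2=O | intermediate
17 | (1R,4aS,8aS)-5,5,8a-trimethyl-1-[2-(2-methyl-1,3-dioxolan-2-yl)ethyl]octahydronaphthalen-2(1H)-one | CC1(OCCO1)CC[C@@H]2[C@@]3(C)CCCC(C)(C)[C@@H]3CCC2=O | intermediate
18 | 2-methyl-2-{2-[(1S,4aS,8aS)-5,5,8a-trimethyl-2-methylidenedecahydronaphthalen-1-yl]ethyl}-1,3-dioxolane | CC1(OCCO1)CC[C@@H]2[C@@]3(C)CCCC(C)(C)[C@@H]3CCC2=C | intermediate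
19 | 4-[(1S,4aS,8aS)-5,5,8a-trimethyl-2-methylidenedecahydronaphthalen-1-yl]butan-2-one | CC(=O)CC[C@@H]1[C@@]2(C)CCCC(C)(C)[C@@H]2CCC1=C | intermediate
20 | terminal lithium enolate of 19 | C=C(O[Li])CC[C@@H]1[C@@]2(C)CCCC(C)(C)[C@@H]2CCC1=C | intermediate
21 | diethyl enol phosphate of 19 | C=C(OP(=O)(OCC)OCC)CC[C@@H]1[C@@]2(C)CCCC(C)(C)[C@@H]2CCC1=C | intermediate
22 | lithium acetylide (terminal alkyne salt) | [Li]C#CCC[C@@H]1[C@@]2(C)CCCC(C)(C)[C@@H]2CCC1=C | intermediate
23 | (1S,4aS,8aS)-5,5,8a-trimethyl-2-methylidene-1-(pent-3-yn-1-yl)decahydronaphthalene | CC#CCC[C@@H]1[C@@]2(C)CCCC(C)(C)[C@@H]2CCC1=C | intermediate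
24 | (1R,2R,4aS,8aS)-5,5,8a-trimethyl-1-(pent-3-yn-1-yl)octahydro-1H-spiro[naphthalene-2,2'-oxirane] | CC#CCC[C@@H]1[C@@]2(C)CCCC(C)(C)[C@@H]2CC[C@]13CO3 | intermediate
25 | (1R,2R,4aS,8aS)-2,5,5,8a-tetramethyl-1-(pent-3-yn-1-yl)decahydronaphthalen-2-ol | CC#CCC[C@@H]1[C@@]2(C)CCCC(C)(C)[C@@H]2CC[C@@]1(C)O | intermediate
26 | alkenylzirconocene (Zr on the methyl-bearing alkene carbon, O-zirconated) | C/C(=C\CC[C@@H]1[C@@]2(C)CCCC(C)(C)[C@@H]2CC[C@@]1(C)O[Zr](Cl)(C3C=CC=C3)C3C=CC=C3)[Zr](Cl)(C4C=CC=C4)C4C=CC=C4 | intermediate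
27 | (1R,2R,4aS,8aS)-1-[(3E)-4-iodopent-3-en-1-yl]-2,5,5,8a-tetramethyldecahydronaphthalen-2-ol | C/C(I)=C\CC[C@@H]1[C@@]2(C)CCCC(C)(C)[C@@H]2CC[C@@]1(C)O | intermediate
28 | alkenyllithium (lithium alkoxide) from 27 | C/C([Li])=C\CC[C@@H]1[C@@]2(C)CCCC(C)(C)[C@@H]2CC[C@@]1(C)O[Li] | intermediate
29 | (1R,2R,4aS,8aS)-1-[(3E)-6-hydroxy-4-methylhex-3-en-1-yl]-2,5,5,8a-tetramethyldecahydronaphthalen-2-ol | OCC/C(C)=C/CC[C@@H]1[C@@]2(C)CCCC(C)(C)[C@@H]2CC[C@@]1(C)O | intermediate
30 | primary methanesulfonate of 29 | CS(=O)(=O)OCC/C(C)=C/CC[C@@H]1[C@@]2(C)CCCC(C)(C)[C@@H]2CC[C@@]1(C)O | intermediate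
31 | (1R,2R,4aS,8aS)-1-[(3E)-6-bromo-4-methylhex-3-en-1-yl]-2,5,5,8a-tetramethyldecahydronaphthalen-2-ol | BrCC/C(C)=C/CC[C@@H]1[C@@]2(C)CCCC(C)(C)[C@@H]2CC[C@@]1(C)O | intermediate
32 | 3-methylcyclohex-2-en-1-one | CC1=CC(=O)CCC1 | starting material
33 | lithium 3,3-dimethylcyclohex-1-en-1-olate | CC1(C)CCCC(O[Li])=C1 | intermediate
34 | 3,3-dimethylcyclohex-1-en-1-yl trifluoromethanesulfonate | CC1(C)CCCC(OS(=O)(=O)C(F)(F)F)=C1 | intermediate
35 | (3,3-dimethylcyclohex-1-en-1-yl)methanol | CC1(C)CCCC(CO)=C1 | intermediate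
36 | (3,3-dimethylcyclohex-1-en-1-yl)methyl methanesulfonate | CC1(C)CCCC(COS(C)(=O)=O)=C1 | intermediate
37 | 1-(chloromethyl)-3,3-dimethylcyclohex-1-ene | CC1(C)CCCC(CCl)=C1 | intermediate
38 | chloromagnesium alkoxide of 31 | BrCC/C(C)=C/CC[C@@H]1[C@@]2(C)CCCC(C)(C)[C@@H]2CC[C@@]1(C)O[Mg]Cl | intermediate
39 | Grignard reagent from 38 | Br[Mg]CC/C(C)=C/CC[C@@H]1[C@@]2(C)CCCC(C)(C)[C@@H]2CC[C@@]1(C)O[Mg]Cl | intermediate
40 | ambrein, (1R,2R,4aS,8aS)-1-{(3E)-6-[(1S)-2,2-dimethyl-6-methylidenecyclohexyl]-4-methylhex-3-en-1-yl}-2,5,5,8a-tetramethyldecahydronaphthalen-2-ol | C=C1CCCC(C)(C)[C@@H]1CC/C(C)=C/CC[C@@H]1[C@@]2(C)CCCC(C)(C)[C@@H]2CC[C@@]1(C)O | target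

**Totals**
Total step count: 20. Longest linear sequence: 17 steps (steps 1–16 and 20, from 2,2,6-trimethylcyclohexanone).

**Steps most likely to fail**

Step 7. The carbenoid may decompose to a bromo-epoxide, the ketone may be enolised instead of attacked, or the sp3 carbon C9 may migrate in place of C6. The fallback fixes the regiochemistry by the position of an enol ether and opens a cyclopropane oxidatively. It sets out from 11 and comes back at 17. Reduction of 11 with Li in NH3/THF and trapping of the enolate with Me3SiCl/Et3N should give the silyl enol ether F1 with its double bond between C8 and C6. Simmons–Smith cyclopropanation (Et2Zn, CH2I2) should give the siloxycyclopropane F2. Ito–Saegusa oxidative opening of the internal cyclopropane bond with FeCl3 in DMF should give the ring-enlarged β-chloro ketone F3. Elimination with NaOAc in MeOH and equilibration with NaOMe should give the trans-fused enone F4. Hydrogenation and NaOMe equilibration as in step 8 then give 17.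

Step 20. Attack at the unhindered CH2 terminus (SN2 instead of SN2′) may dominate because the γ-carbon is neopentylic, or facial selectivity may be poor. The fallback sets the ring C centre by separation of enantiomers and joins the halves by sp2–sp3 cross-coupling. It sets out from 35 and 27 and comes back at 40. Johnson–Claisen rearrangement of 35 (MeC(OEt)3, cat. EtCO2H, 140 °C) should give the racemic ester F5, and LiAlH4 the racemic alcohol F6. Chromatography on a chiral stationary phase gives the (S)-alcohol F7. I2/PPh3/imidazole gives the iodide F8, and zinc insertion in THF the alkylzinc iodide F9. Negishi coupling of F9 (excess) with vinyl iodide 27 under Pd(PPh3)4 catalysis gives 40.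

Step 12. Facial selectivity of the epoxidation may be low, which would give the C8 epimer after step 13. The fallback replaces epoxidation and reduction by a radical hydration. It sets out from 23 and comes back at 25. Mukaiyama hydration (Co(acac)2 cat., PhSiH3, O2, i-PrOH) should generate the tertiary C8 radical by hydrogen-atom transfer to the exocyclic alkene; capture of O2 from the less hindered α face and reduction of the peroxide give 25 directly. No new compound is made.

**Further compounds**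
F1 | step 7 | trimethylsilyl enol ether from 11 (C8=C6 enol ether, saturated at C5) | CC1(OCCO1)CCC2[C@@]3(C)CCCC(C)(C)C3C=C2O[Si](C)(C)C
F2 | step 7 | siloxycyclopropane from F1 (cyclopropane C6–C7–C8) | CC1(OCCO1)CCC2[C@@]3(C)CCCC(C)(C)C3C4CC24O[Si](C)(C)C
F3 | step 7 | ring-enlarged β-chloro ketone (chlorine at C6) | CC1(OCCO1)CCC2[C@@]3(C)CCCC(C)(C)C3C(Cl)CC2=O
F4 | step 7 | trans-fused enone, 5,5,8a-trimethyl-1-[2-(2-methyl-1,3-dioxolan-2-yl)ethyl]-4a,5,6,7,8,8a-hexahydronaphthalen-2(1H)-one (C1 epimers) | CC1(OCCO1)CCC2[C@@]3(C)CCCC(C)(C)[C@@H]3C=CC2=O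
F5 | step 20 | ethyl 2-(2,2-dimethyl-6-methylidenecyclohexyl)acetate (racemic) | CCOC(=O)CC1C(=C)CCCC1(C)C
F6 | step 20 | 2-(2,2-dimethyl-6-methylidenecyclohexyl)ethan-1-ol (racemic) | OCCC1C(=C)CCCC1(C)C
F7 | step 20 | 2-[(1S)-2,2-dimethyl-6-methylidenecyclohexyl]ethan-1-ol | C=C1CCCC(C)(C)[C@@H]1CCO
F8 | step 20 | (2S)-2-(2-iodoethyl)-1,1-dimethyl-3-methylidenecyclohexane | C=C1CCCC(C)(C)[C@@H]1CCI
F9 | step 20 | {2-[(1S)-2,2-dimethyl-6-methylidenecyclohexyl]ethyl}zinc iodide | C=C1CCCC(C)(C)[C@@H]1CC[Zn]I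
F0 | step 12 | none | none
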